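**Strategy**

- Cuts: first the sixteen benzylic C–O bonds (fourteen benzyl ethers and the two arms of a m-xylylene bridge), then the interflavan C4–C8 bond, then the two O3 ester bonds, last the two galloyl O4–CH2 ether bonds.
- Enabling feature: each flavan carries a galloyl ester on O3 of ring C, and the para oxygens (O4) of the two galloyl rings can be tied by a m-xylylene diether. This puts C4 of ring C of one flavan and C8 of ring A of the other in one 26-membered ring, and the bridge later leaves as m-xylene.
- Forward order: all six-membered rings are bought. The bridged digallic acid is made, esterified twice with benzylated epigallocatechin, one flavan is oxidised at C4, the macrocycle is closed by cation–arene coupling, and hydrogenolysis opens it again to the target.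
- Stereochemistry: C2 and C3 of both units (2R,3R) come unchanged from (−)-epigallocatechin; C4 of the upper unit is set in the ring closure by attack anti to the 3-O-galloyl group (3,4-trans, 4β).

Key step: step 7

Remark: where one reagent reacts at several equivalent sites in one operation (steps 1 to 5 and 8), the partly reacted species are consumed under the same conditions and are not counted as separate intermediates. The C4 ether centre of 9 is drawn β, but its configuration is immaterial because it is lost on ionisation.

**Route**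

Step 1
Reactants: 1 (−)-epigallocatechin
Product: 2 5,7,3',4',5'-penta-O-benzyl-(−)-epigallocatechin (3-OH free, 2R,3R)
Conditions: BnBr (5.5 equiv), K2CO3, DMF (degassed), −10 °C to rt, argon
Reagents that add atoms: benzyl bromide, BrCc1ccccc1
Why: Williamson O-alkylation in which carbonate deprotonates the five phenols but not the secondary 3-OH, while low temperature and exclusion of air hold back C-benzylation of ring A and base-induced epimerisation at C2, so both stereocentres pass through untouched.

Step 2
Reactants: 3 methyl gallate (3 equiv); 4 1,3-bis(bromomethyl)benzene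
Product: 5 dimethyl 4,4'-[1,3-phenylenebis(methyleneoxy)]bis(3,5-dihydroxybenzoate)
Conditions: KHCO3, KI (cat.), DMF, rt to 40 °C, argon
Reagents that add atoms: none
Why: Williamson etherification made regioselective by acidity, since the 4-OH para to the ester is the only phenol appreciably deprotonated by hydrogencarbonate, and the excess of 3 ensures that each benzylic bromide meets a fresh gallate instead of building oligomers.

Step 3
Reactants: 5 dimethyl 4,4'-[1,3-phenylenebis(methyleneoxy)]bis(3,5-dihydroxybenzoate)
Product: 6 dimethyl 4,4'-[1,3-phenylenebis(methyleneoxy)]bis[3,5-bis(benzyloxy)benzoate]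
Conditions: BnBr (5 equiv), K2CO3, DMF, 50 °C
Reagents that add atoms: benzyl bromide, BrCc1ccccc1
Why: exhaustive Williamson benzylation of the four remaining phenols, which are protected in the same way as the flavan phenols so that a single hydrogenolysis clears everything at the end.

Step 4
Reactants: 6 dimethyl 4,4'-[1,3-phenylenebis(methyleneoxy)]bis[3,5-bis(benzyloxy)benzoate]
Product: 7 4,4'-[1,3-phenylenebis(methyleneoxy)]bis[3,5-bis(benzyloxy)benzoic acid]
Conditions: LiOH (aq), THF/MeOH, 50 °C; then 1 M HCl
Reagents that add atoms: lithium hydroxide, [Li+].[OH-]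
Why: ordinary saponification of two methyl benzoates by acyl–oxygen cleavage, to which benzyl aryl ethers are inert.

Step 5
Reactants: 7 bridged diacid (1 equiv); 2 penta-O-benzyl-(−)-epigallocatechin (2.2 equiv)
Product: 8 C2-symmetric tethered bis(epigallocatechin gallate) perbenzyl ether (diester of 7 with two molecules of 2 through O3)
Conditions: DCC (2.6 equiv), DMAP (0.5 equiv), CH2Cl2, 0 °C to rt
Reagents that add atoms: none
Why: Steglich esterification, the standard way to galloylate the axial 3-OH of benzylated epi-series flavan-3-ols, which forms the acyl–oxygen bond and leaves the C3–O bond and hence both stereocentres intact.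

Step 6
Reactants: 8 tethered bis(epigallocatechin gallate) perbenzyl ether
Product: 9 mono-4β-(2-ethoxyethoxy) derivative of 8 (one flavan oxidised at C4, ether trans to the 3-O-acyl group)
Conditions: DDQ (1.0 equiv, in portions), 2-ethoxyethanol (10 equiv), CH2Cl2, 0 °C to rt; chromatography, recovered 8 recycled
Reagents that add atoms: 2-ethoxyethanol, CCOCCO
Why: DDQ benzylic oxidation by hydride abstraction from C4, which is activated by the alkoxy groups of ring A, followed by trapping of the cation with the alcohol anti to the 3-O-acyl group; the two flavans are equivalent and electronically insulated, so one equivalent of oxidant should give the mono-ether as main product beside recoverable 8 and a separable bis-ether.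

Step 7
Reactants: 9 mono-4β-(2-ethoxyethoxy) tethered bis-flavan
Product: 10 26-membered macrocyclic 4β→8 linked dimer, fully benzylated, xylylene bridge in place
Conditions: Me3SiOTf (0.3 equiv), 4 Å MS, CH2Cl2, −40 °C, 9 added by syringe pump to about 0.5 mM; Et3N quench
Reagents that add atoms: none
Why: Me3SiOTf ionises the 4-(2-ethoxyethoxy) group to a flavan-4-yl cation that is delocalised onto O5, O7 and O1 of ring A (a quinone-methide-type oxocarbenium ion) and is probably bridged on the α face by the carbonyl of the 3-O-galloyl ester; C8 of ring A of the unoxidised flavan attacks C4 in an electrophilic aromatic substitution, and loss of the C8 proton regenerates the silyl triflate. The closest known reaction type is the Lewis-acid-promoted condensation of 4-alkoxy benzyl-protected flavan-3-ol electrophiles with benzylated flavan nucleophiles, which also runs intramolecularly when the two units are joined from O3 to O3 by a diester chain. The only ring closed is the 26-membered macrocycle C4–C3–O–CO–galloyl (C1 to C4)–O–CH2–C6H4–CH2–O–galloyl (C4 to C1)–CO–O–C3–C2–O1–C8a–C8, formed at high dilution in a closure that is endo with respect to the attacked C8–C8a bond of the arene. The single new stereocentre, C4 of the upper unit, is set by the substrate: the pseudoaxial 3-O-galloyl group and its carbonyl participation occupy the α face, so the arene should enter from the β face to give the 3,4-trans (4β) bond, and the 17-atom chain between the two O3 atoms is long enough to let the second flavan swing round to that face instead of being delivered syn to O3 as a short chain would. The step needs C8 over C6 and ring closure over oligomerisation: both positions give the same ring size, so the regiochemistry rests on the intrinsically higher nucleophilicity and lower hindrance of C8 next to the ring oxygen compared with C6 between two benzyloxy groups, while slow addition at sub-millimolar concentration favours the intramolecular path. Because the tether makes the coupling equimolar, no excess of nucleophile is needed and no acylation is required later at the hindered O3 beside the interflavan bond.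

Step 8
Reactants: 10 macrocyclic perbenzylated dimer
Product: 11 rhodisin, (−)-epigallocatechin 3-O-gallate-(4β→8)-(−)-epigallocatechin 3-O-gallate
Conditions: H2 (1 atm), Pd(OH)2 on carbon, THF/MeOH/H2O, rt; filtration under argon, lyophilisation
Reagents that add atoms: none
Why: heterogeneous catalytic hydrogenolysis of benzyl aryl ethers should cleave the fourteen O-benzyl groups and both O–CH2 bonds of the xylylene bridge in one operation, opening the macrocycle, while the esters, the C4–C8 bond and the ring C ether are known to survive these neutral conditions and no stereocentre is touched.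

**Compound list**

1 | (−)-epigallocatechin (2R,3R) | O[C@@H]1Cc2c(O)cc(O)cc2O[C@@H]1c1cc(O)c(O)c(O)c1 | starting material
2 | 5,7,3',4',5'-penta-O-benzyl-(−)-epigallocatechin (2R,3R, 3-OH free) | O[C@@H]1Cc2c(OCc3ccccc3)cc(OCc3ccccc3)cc2O[C@@H]1c1cc(OCc2ccccc2)c(OCc2ccccc2)c(OCc2ccccc2)c1 | intermediate
3 | methyl gallate | COC(=O)c1cc(O)c(O)c(O)c1 | starting material
4 | 1,3-bis(bromomethyl)benzene | BrCc1cccc(CBr)c1 | starting material
5 | dimethyl 4,4'-[1,3-phenylenebis(methyleneoxy)]bis(3,5-dihydroxybenzoate) | COC(=O)c1cc(O)c(OCc2cccc(COc3c(O)cc(C(=O)OC)cc3O)c2)c(O)c1 | intermediate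
6 | dimethyl 4,4'-[1,3-phenylenebis(methyleneoxy)]bis[3,5-bis(benzyloxy)benzoate] | COC(=O)c1cc(OCc2ccccc2)c(OCc2cccc(COc3c(OCc4ccccc4)cc(C(=O)OC)cc3OCc3ccccc3)c2)c(OCc2ccccc2)c1 | intermediate
7 | 4,4'-[1,3-phenylenebis(methyleneoxy)]bis[3,5-bis(benzyloxy)benzoic acid] | OC(=O)c1cc(OCc2ccccc2)c(OCc2cccc(COc3c(OCc4ccccc4)cc(C(=O)O)cc3OCc3ccccc3)c2)c(OCc2ccccc2)c1 | intermediate
8 | C2-symmetric tethered bis(epigallocatechin gallate) perbenzyl ether (2R,3R in both flavans) | O=C(O[C@@H]1Cc2c(OCc3ccccc3)cc(OCc3ccccc3)cc2O[C@@H]1c1cc(OCc2ccccc2)c(OCc2ccccc2)c(OCc2ccccc2)c1)c1cc(OCc2ccccc2)c(OCc2cccc(COc3c(OCc4ccccc4)cc(C(=O)O[C@@H]5Cc6c(OCc7ccccc7)cc(OCc7ccccc7)cc6O[C@@H]5c5cc(OCc6ccccc6)c(OCc6ccccc6)c(OCc6ccccc6)c5)cc3OCc4ccccc4)c2)c(OCc2ccccc2)c1 | intermediate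
9 | mono-4β-(2-ethoxyethoxy) derivative of 8 (ether trans to the 3-O-acyl group) | O=C(O[C@@H]1[C@@H](OCCOCC)c2c(OCc3ccccc3)cc(OCc3ccccc3)cc2O[C@@H]1c1cc(OCc2ccccc2)c(OCc2ccccc2)c(OCc2ccccc2)c1)c1cc(OCc2ccccc2)c(OCc2cccc(COc3c(OCc4ccccc4)cc(C(=O)O[C@@H]5Cc6c(OCc7ccccc7)cc(OCc7ccccc7)cc6O[C@@H]5c5cc(OCc6ccccc6)c(OCc6ccccc6)c(OCc6ccccc6)c5)cc3OCc4ccccc4)c2)c(OCc2ccccc2)c1 | intermediate
10 | 26-membered macrocyclic 4β→8 linked dimer, fourteen benzyl ethers and the xylylene bridge in place | O=C(O[C@@H]1[C@@H]%10c2c(OCc3ccccc3)cc(OCc3ccccc3)cc2O[C@@H]1c1cc(OCc2ccccc2)c(OCc2ccccc2)c(OCc2ccccc2)c1)c1cc(OCc2ccccc2)c(OCc2cccc(COc3c(OCc4ccccc4)cc(C(=O)O[C@@H]5Cc6c(OCc7ccccc7)cc(OCc7ccccc7)c%10c6O[C@@H]5c5cc(OCc6ccccc6)c(OCc6ccccc6)c(OCc6ccccc6)c5)cc3OCc4ccccc4)c2)c(OCc2ccccc2)c1 | intermediate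
11 | rhodisin, epigallocatechin 3-O-gallate-(4β→8)-epigallocatechin 3-O-gallate | O=C(O[C@@H]1[C@@H](c2c(O)cc(O)c3c2O[C@H](c2cc(O)c(O)c(O)c2)[C@H](OC(=O)c2cc(O)c(O)c(O)c2)C3)c2c(O)cc(O)cc2O[C@@H]1c1cc(O)c(O)c(O)c1)c1cc(O)c(O)c(O)c1 | target

**Count and risks**

Total steps: 8. Longest linear sequence: 7 (steps 2 to 8, from methyl gallate and the dibromide).

Steps most likely to fail:

1. Step 7. The tether may deliver ring A of the second flavan to the α face (3,4-cis) or to C6, or ring closure may lose to oligomerisation. The fallback gives up the tether and forms the same C4–C8 bond intermolecularly. It sets out from 2, which is esterified with commercial 3,4,5-tris(benzyloxy)benzoic acid (DCC, DMAP) to octa-O-benzyl-(−)-epigallocatechin gallate F1. Part of F1 is oxidised with DDQ and 2-ethoxyethanol, the reaction already used in step 6, to 4β-(2-ethoxyethoxy)-octa-O-benzyl-epigallocatechin gallate F2. Condensation of F2 with an excess of F1 (4 to 5 equiv, recoverable) under Me3SiOTf in CH2Cl2 at −40 °C should give hexadeca-O-benzyl epigallocatechin gallate-(4β→8)-epigallocatechin gallate F3, with the 3-O-galloyl group directing trans attack. Hydrogenolysis (H2, Pd(OH)2 on carbon) rejoins the route at 11.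

2. Step 6. Hydride abstraction may be slow on the 3-O-acylated flavan, or the mixture of unreacted, mono-oxidised and bis-oxidised material may resist separation. The fallback oxidises before tethering. It sets out from 2, whose free 3-OH form is the best-precedented substrate: DDQ and 2-ethoxyethanol should give 4β-(2-ethoxyethoxy)-penta-O-benzyl-epigallocatechin F4. Separately, 2 is esterified with an excess (3 equiv) of diacid 7 (DCC, DMAP) to the mono-ester mono-acid F5, the surplus diacid being recovered by base extraction. Esterification of F5 with F4 (DCC, DMAP) rejoins the route at 9 without any statistical oxidation.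

3. Step 2. Alkylation may stray to O3 or O5, or one gallate may be alkylated more than once, giving regioisomeric and oligomeric ethers. The fallback masks O3 and O5 as acetates. It sets out from 3, which is peracetylated (Ac2O, pyridine) to methyl 3,4,5-triacetoxybenzoate F6. With 4, K2CO3 and KI in refluxing acetone the 4-acetate, the most labile because it is para to the ester, should be cleaved selectively and the phenoxide alkylated in situ to dimethyl 4,4'-[1,3-phenylenebis(methyleneoxy)]bis(3,5-diacetoxybenzoate) F7. Methanolysis of the four acetates (K2CO3, MeOH, rt) rejoins the route at 5.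

**Further compounds**

F1 | step 7 | octa-O-benzyl-(−)-epigallocatechin gallate | O=C(O[C@@H]1Cc2c(OCc3ccccc3)cc(OCc3ccccc3)cc2O[C@@H]1c1cc(OCc2ccccc2)c(OCc2ccccc2)c(OCc2ccccc2)c1)c1cc(OCc2ccccc2)c(OCc2ccccc2)c(OCc2ccccc2)c1
F2 | step 7 | 4β-(2-ethoxyethoxy)-octa-O-benzyl-epigallocatechin gallate | O=C(O[C@@H]1[C@@H](OCCOCC)c2c(OCc3ccccc3)cc(OCc3ccccc3)cc2O[C@@H]1c1cc(OCc2ccccc2)c(OCc2ccccc2)c(OCc2ccccc2)c1)c1cc(OCc2ccccc2)c(OCc2ccccc2)c(OCc2ccccc2)c1
F3 | step 7 | hexadeca-O-benzyl epigallocatechin gallate-(4β→8)-epigallocatechin gallate | O=C(O[C@@H]1[C@@H](c2c(OCc4ccccc4)cc(OCc4ccccc4)c3c2O[C@H](c2cc(OCc4ccccc4)c(OCc4ccccc4)c(OCc4ccccc4)c2)[C@H](OC(=O)c2cc(OCc4ccccc4)c(OCc4ccccc4)c(OCc4ccccc4)c2)C3)c2c(OCc3ccccc3)cc(OCc3ccccc3)cc2O[C@@H]1c1cc(OCc2ccccc2)c(OCc2ccccc2)c(OCc2ccccc2)c1)c1cc(OCc2ccccc2)c(OCc2ccccc2)c(OCc2ccccc2)c1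
F4 | step 6 | 4β-(2-ethoxyethoxy)-5,7,3',4',5'-penta-O-benzyl-epigallocatechin | O[C@@H]1[C@@H](OCCOCC)c2c(OCc3ccccc3)cc(OCc3ccccc3)cc2O[C@@H]1c1cc(OCc2ccccc2)c(OCc2ccccc2)c(OCc2ccccc2)c1
F5 | step 6 | mono-ester of diacid 7 with one molecule of 2 (second carboxylic acid free) | O=C(O[C@@H]1Cc2c(OCc3ccccc3)cc(OCc3ccccc3)cc2O[C@@H]1c1cc(OCc2ccccc2)c(OCc2ccccc2)c(OCc2ccccc2)c1)c1cc(OCc2ccccc2)c(OCc2cccc(COc3c(OCc4ccccc4)cc(C(=O)O)cc3OCc4ccccc4)c2)c(OCc2ccccc2)c1
F6 | step 2 | methyl 3,4,5-triacetoxybenzoate | COC(=O)c1cc(OC(C)=O)c(OC(C)=O)c(OC(C)=O)c1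
F7 | step 2 | dimethyl 4,4'-[1,3-phenylenebis(methyleneoxy)]bis(3,5-diacetoxybenzoate) | COC(=O)c1cc(OC(C)=O)c(OCc2cccc(COc3c(OC(C)=O)cc(C(=O)OC)cc3OC(C)=O)c2)c(OC(C)=O)c1
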